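The trans-decalin is opened at C4–C5 and C9–C10, unfolding rings A and B into an acyclic E,E-diene headed by an α-methyl β-keto ester. The key step, an oxidative radical bicyclization with Mn(OAc)3 and Cu(OAc)2, closes ring A at C4–C5 and ring B at C9–C10 in one operation and sets C4, C5, C9 and C10. It exploits the quaternary C4 of ring A: its oxygenated carbon C19, paired with a temporary C3 ketone, makes C4 a 1,3-dicarbonyl radical site, and C19 ends cis to the C10 methyl. A (1R,2S,5R)-8-phenylmenthyl ester at C19 relays absolute configuration. The 13Z acid chain is attached last by a stereoretentive Negishi coupling.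

Key step: step 7

Remark on numbering: labdane numbering is used. Ring A is C1–C5/C10 and ring B is C5–C10; C18 is the 4α-methyl, C19 the 4β carbon, C20 the 10β-methyl, C17 the methyl on C8, and C11–C16 the side chain on C9. The target is 19-angeloyloxy-labda-7,13Z-dien-15-oic acid.

Assumption: the (1R,2S,5R)-8-phenylmenthyl ester is taken to steer the radical cyclization of the α-methyl keto ester into the 5α-H,10β-methyl series; if the opposite sense were found, the enantiomeric auxiliary would be used with no other change.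

Step 1
Reactants: 1 geranyl bromide, (2E)-1-bromo-3,7-dimethylocta-2,6-diene; 2 (chloromethyl)(isopropoxy)dimethylsilane
Product: 5 homogeraniol, (3E)-4,8-dimethylnona-3,7-dien-1-ol, via Grignard reagent 3 (not isolated), via homoallylsilane 4 (not isolated)
Conditions: 2, Mg, THF, reflux; then 1, CuI (10 mol %), THF, 0 °C; then KF, KHCO3, 30% H2O2, MeOH/THF, rt
Reagents that add atoms: hydrogen peroxide, OO; magnesium, [Mg] (stays in intermediate 3 only)
Why: nucleophilic hydroxymethylation, in which copper-catalysed SN2 coupling of the silylmethyl Grignard reagent with the allylic bromide keeps the E alkene and Tamao–Fleming oxidation of the alkoxysilane turns C–Si into C–OH without touching the alkenes.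

Step 2
Reactants: 5 homogeraniol
Product: 6 homogeranyl pivalate, (3E)-4,8-dimethylnona-3,7-dien-1-yl pivalate
Conditions: PivCl, pyridine, DMAP (cat.), CH2Cl2, 0 °C to rt
Reagents that add atoms: pivaloyl chloride, CC(C)(C)C(=O)Cl
Why: standard acylation of an unhindered primary alcohol; the pivalate should survive the dianion and the acetic acid of later steps and is removed by the hydride step that is needed anyway.

Step 3
Reactants: 6 homogeranyl pivalate
Product: 7 (3E,7E)-9-hydroxy-4,8-dimethylnona-3,7-dien-1-yl pivalate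
Conditions: SeO2 (0.1 equiv), t-BuOOH (3 equiv), salicylic acid (0.1 equiv), CH2Cl2, rt
Reagents that add atoms: tert-butyl hydroperoxide, CC(C)(C)OO (terminal oxidant; the oxygen is delivered through SeO2, O=[Se]=O)
Why: Riley allylic oxidation (ene reaction, then [2,3]-sigmatropic shift), which is expected to hydroxylate the trans-methyl of the terminal isopropylidene group E-selectively.

Step 4
Reactants: 7 allylic alcohol
Product: 8 (3E,7E)-9-bromo-4,8-dimethylnona-3,7-dien-1-yl pivalate
Conditions: CBr4, PPh3, CH2Cl2, 0 °C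
Reagents that add atoms: carbon tetrabromide, BrC(Br)(Br)Br
Why: Appel reaction, SN2 displacement of the primary allylic oxyphosphonium that should proceed without allylic transposition and with the E geometry kept.

Step 5
Reactants: 9 ethyl 2-methyl-3-oxobutanoate; 10 (1R,2S,5R)-8-phenylmenthol, (1R,2S,5R)-5-methyl-2-(2-phenylpropan-2-yl)cyclohexan-1-ol
Product: 11 (1R,2S,5R)-8-phenylmenthyl 2-methyl-3-oxobutanoate (mixture of C2 epimers)
Conditions: DMAP (0.3 equiv), toluene, reflux, 4 Å molecular sieves in a Soxhlet to remove EtOH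
Reagents that add atoms: none
Why: DMAP-catalysed transesterification of a β-keto ester, which runs through the acylketene and is therefore feasible with a hindered secondary alcohol; the C2 centre is erased later.

Step 6
Reactants: 11 auxiliary keto ester; 8 allylic bromide
Product: 13 (1R,2S,5R)-8-phenylmenthyl (6E,10E)-2,6,10-trimethyl-3-oxo-13-(pivaloyloxy)trideca-6,10-dienoate (mixture of C2 epimers), via dianion 12 (not isolated)
Conditions: 11, NaH, THF, 0 °C; n-BuLi, 0 °C; then 8, 0 °C; 1 M HCl work-up
Reagents that add atoms: sodium hydride, [Na+].[H-] and n-butyllithium, [Li]CCCC (their metals stay in intermediate 12 only)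
Why: γ-alkylation of a β-keto ester dianion, whose terminal carbanion is the more reactive site and should attack the allylic bromide by SN2 far faster than the pivalate carbonyl.

Step 7
Reactants: 13 acyclic keto ester
Product: 14 (1R,2S,5R)-8-phenylmenthyl 3-oxo-12-(pivaloyloxy)-13,14,15,16-tetranorlabd-8(17)-en-19-oate (4β-ester, 4α-methyl, 5α-H, 9β side chain, 10β-methyl)
Conditions: Mn(OAc)3·2H2O (2.2 equiv), Cu(OAc)2·H2O (1.0 equiv), degassed AcOH, rt
Reagents that add atoms: none
Why: Trivalent manganese oxidises the enol of 13 to the tertiary C4 radical, which adds 6-endo-trig to C5 of the C5=C10 alkene (closing ring A); the tertiary C10 radical then adds 6-endo-trig to C9 of the C8=C9 alkene (closing ring B), and divalent copper oxidises the tertiary C8 radical with loss of a C17 hydrogen to the exocyclic alkene. The closest known reaction type is the Mn(OAc)3/Cu(OAc)2 oxidative polyene cyclisation of α-methyl β-keto esters, including its chiral 8-phenylmenthyl ester variant. Both closures pass through chair-like transition states, so the two E alkenes translate into the trans ring fusion (C5-H α, C10-methyl β) and the equatorial β side chain at C9, and at C4 the ester takes the axial position cis to the C10 methyl while the methyl goes equatorial. Absolute configuration is relayed from the auxiliary, whose phenyl ring covers one face of the planar C4 radical so that C5 bonds to the open face. The step needs 6-endo over 5-exo closure, secured by the methyl groups on C10 and C8 that block the internal alkene carbons and make each new radical tertiary, and it needs the cascade to stop after ring B, secured by the absence of any further alkene and by the copper salt. Any Δ7 isomer 15 formed alongside 14 is not separated, because step 8 converges both.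

Step 8
Reactants: 14 exocyclic alkene
Product: 15 (1R,2S,5R)-8-phenylmenthyl 3-oxo-12-(pivaloyloxy)-13,14,15,16-tetranorlabd-7-en-19-oate
Conditions: Co(salen)Cl (salen = N,N'-bis(3,5-di-tert-butylsalicylidene)-1,2-cyclohexanediaminate; 3 mol %), PhSiH3 (6 mol %), benzene, rt
Reagents that add atoms: none
Why: hydrogen-atom-transfer alkene isomerisation, in which a cobalt hydride adds H to C17 and the tertiary C8 radical gives back H from the accessible C7 methylene rather than the hindered C9 methine; trisubstituted alkenes are not re-engaged, so the Δ7 alkene should result with C9 untouched.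

Step 9
Reactants: 15 Δ7 keto ester
Product: 16 C3 tosylhydrazone of 15
Conditions: TsNHNH2, PPTS (cat.), EtOH, reflux
Reagents that add atoms: p-toluenesulfonohydrazide, Cc1ccc(cc1)S(=O)(=O)NN
Why: hydrazone condensation at the only ketone, a reaction that 3-oxo terpenoids with a quaternary C4 are known to undergo.

Step 10
Reactants: 16 tosylhydrazone
Product: 17 (1R,2S,5R)-8-phenylmenthyl 12-(pivaloyloxy)-13,14,15,16-tetranorlabd-7-en-19-oate
Conditions: catecholborane, CHCl3, 0 °C to rt; then NaOAc·3H2O, reflux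
Reagents that add atoms: none
Why: Caglioti-type reduction in its mild borane variant: hydride adds to C=N, sulfinate leaves, and the diazene loses N2 to give the C3 methylene under conditions that should leave both esters and the alkene alone.

Step 11
Reactants: 17 diester
Product: 18 13,14,15,16-tetranorlabd-7-ene-12,19-diol
Conditions: LiAlH4, THF, reflux; Fieser work-up
Reagents that add atoms: none
Why: hydride reduction that cleaves the pivalate and reduces the hindered axial C19 ester to the neopentyl alcohol in one operation, with the auxiliary 10 returned for re-use.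

Step 12
Reactants: 18 diol
Product: 19 12-iodo-13,14,15,16-tetranorlabd-7-en-19-ol
Conditions: I2, PPh3, imidazole (1.1 equiv each), CH2Cl2, 0 °C
Reagents that add atoms: iodine, II
Why: Appel-type iodination, site-selective because SN2 displacement of the oxyphosphonium is possible at the unhindered C12 but not at the neopentyl, axial C19.

Step 13
Reactants: 19 iodo alcohol; 20 angelic acid, (2Z)-2-methylbut-2-enoic acid
Product: 22 12-iodo-13,14,15,16-tetranorlabd-7-en-19-yl angelate, via mixed anhydride 21 (not isolated)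
Conditions: 20, 2,4,6-trichlorobenzoyl chloride, Et3N (1.0 equiv), toluene, rt, filter; then 19, toluene, 75 °C, dark
Reagents that add atoms: 2,4,6-trichlorobenzoyl chloride, O=C(Cl)c1c(Cl)cc(Cl)cc1Cl (its atoms stay in intermediate 21 only)
Why: Yamaguchi-type esterification run without a nucleophilic catalyst, conditions under which angelates are expected to form without Z-to-E isomerisation to the tiglate; the alcohol attacks the unhindered angeloyl carbonyl of the anhydride.

Step 14
Reactants: 23 but-2-ynoic acid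
Product: 24 (2Z)-3-iodobut-2-enoic acid
Conditions: NaI, AcOH, 110 °C
Reagents that add atoms: sodium iodide, [Na+].[I-]
Why: hydroiodination of an ynoic acid by anti addition, which places iodine on C3 cis to the carboxyl group (Z).

Step 15
Reactants: 22 iodo angelate; 24 (2Z)-3-iodobut-2-enoic acid
Product: 27 19-angeloyloxy-labda-7,13Z-dien-15-oic acid (target), via alkylzinc iodide 25 (not isolated), via sodium carboxylate 26 (not isolated)
Conditions: 22, Zn dust (activated with TMSCl and BrCH2CH2Br), LiCl, THF, 40 °C; 24, NaH, DMF, 0 °C; combine, PdCl2(dppf) (5 mol %), THF/DMF, rt to 40 °C; 1 M HCl work-up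
Reagents that add atoms: zinc, [Zn] (stays in intermediate 25 only); sodium hydride, [Na+].[H-] (its sodium stays in intermediate 26 only)
Why: Negishi coupling, in which zinc insertion into the primary C–I bond tolerates the angelate and the vinyl iodide adds to zerovalent palladium and couples with retention, so C12 ends cis to the carboxyl group (13Z); coupling of this iodo acid as its carboxylate with organozinc halides is a known reaction type.

Compound list
1 | geranyl bromide | CC(C)=CCC/C(C)=C/CBr | starting material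
2 | (chloromethyl)(isopropoxy)dimethylsilane | CC(C)O[Si](C)(C)CCl | starting material
3 | (isopropoxydimethylsilyl)methylmagnesium chloride | CC(C)O[Si](C)(C)C[Mg]Cl | intermediate (not isolated)
4 | [(3E)-4,8-dimethylnona-3,7-dien-1-yl](isopropoxy)dimethylsilane | CC(C)=CCC/C(C)=C/CC[Si](C)(C)OC(C)C | intermediate (not isolated)
5 | homogeraniol | CC(C)=CCC/C(C)=C/CCO | intermediate
6 | homogeranyl pivalate | CC(C)=CCC/C(C)=C/CCOC(=O)C(C)(C)C | intermediate
7 | (3E,7E)-9-hydroxy-4,8-dimethylnona-3,7-dien-1-yl pivalate | OC/C(C)=C/CC/C(C)=C/CCOC(=O)C(C)(C)C | intermediate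
8 | (3E,7E)-9-bromo-4,8-dimethylnona-3,7-dien-1-yl pivalate | BrC/C(C)=C/CC/C(C)=C/CCOC(=O)C(C)(C)C | intermediate
9 | ethyl 2-methyl-3-oxobutanoate | CCOC(=O)C(C)C(C)=O | starting material
10 | (1R,2S,5R)-8-phenylmenthol | C[C@@H]1CC[C@H]([C@@H](C1)O)C(C)(C)c2ccccc2 | starting material
11 | (1R,2S,5R)-8-phenylmenthyl 2-methyl-3-oxobutanoate | CC(=O)C(C)C(=O)O[C@@H]1C[C@H](C)CC[C@H]1C(C)(C)c2ccccc2 | intermediate
12 | sodium lithium dianion of 11 | [Li+].[Na+].[CH2-]C(=O)[C-](C)C(=O)O[C@@H]1C[C@H](C)CC[C@H]1C(C)(C)c2ccccc2 | intermediate (not isolated)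
13 | (1R,2S,5R)-8-phenylmenthyl (6E,10E)-2,6,10-trimethyl-3-oxo-13-(pivaloyloxy)trideca-6,10-dienoate | CC(C(=O)CC/C(C)=C/CC/C(C)=C/CCOC(=O)C(C)(C)C)C(=O)O[C@@H]1C[C@H](C)CC[C@H]1C(C)(C)c2ccccc2 | intermediate
14 | 8-phenylmenthyl 3-oxo-12-(pivaloyloxy)-13,14,15,16-tetranorlabd-8(17)-en-19-oate | O=C(O[C@@H]1C[C@H](C)CC[C@H]1C(C)(C)c2ccccc2)[C@@]3(C)C(=O)CC[C@]4(C)[C@@H](CCOC(=O)C(C)(C)C)C(=C)CC[C@@H]34 | intermediate
15 | 8-phenylmenthyl 3-oxo-12-(pivaloyloxy)-13,14,15,16-tetranorlabd-7-en-19-oate | O=C(O[C@@H]1C[C@H](C)CC[C@H]1C(C)(C)c2ccccc2)[C@@]3(C)C(=O)CC[C@]4(C)[C@@H](CCOC(=O)C(C)(C)C)C(C)=CC[C@@H]34 | intermediate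
16 | C3 tosylhydrazone of 15 | O=C(O[C@@H]1C[C@H](C)CC[C@H]1C(C)(C)c2ccccc2)[C@@]3(C)C(=NNS(=O)(=O)c5ccc(C)cc5)CC[C@]4(C)[C@@H](CCOC(=O)C(C)(C)C)C(C)=CC[C@@H]34 | intermediate
17 | 8-phenylmenthyl 12-(pivaloyloxy)-13,14,15,16-tetranorlabd-7-en-19-oate | O=C(O[C@@H]1C[C@H](C)CC[C@H]1C(C)(C)c2ccccc2)[C@@]3(C)CCC[C@]4(C)[C@@H](CCOC(=O)C(C)(C)C)C(C)=CC[C@@H]34 | intermediate
18 | 13,14,15,16-tetranorlabd-7-ene-12,19-diol | OC[C@@]1(C)CCC[C@]2(C)[C@@H](CCO)C(C)=CC[C@@H]12 | intermediate
19 | 12-iodo-13,14,15,16-tetranorlabd-7-en-19-ol | OC[C@@]1(C)CCC[C@]2(C)[C@@H](CCI)C(C)=CC[C@@H]12 | intermediate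
20 | angelic acid | C/C=C(/C)C(=O)O | starting material
21 | angelic 2,4,6-trichlorobenzoic anhydride | C/C=C(/C)C(=O)OC(=O)c1c(Cl)cc(Cl)cc1Cl | intermediate (not isolated)
22 | 12-iodo-13,14,15,16-tetranorlabd-7-en-19-yl angelate | C/C=C(/C)C(=O)OC[C@@]1(C)CCC[C@]2(C)[C@@H](CCI)C(C)=CC[C@@H]12 | intermediate
23 | but-2-ynoic acid | CC#CC(=O)O | starting material
24 | (2Z)-3-iodobut-2-enoic acid | C/C(I)=C/C(=O)O | intermediate
25 | alkylzinc iodide from 22 | C/C=C(/C)C(=O)OC[C@@]1(C)CCC[C@]2(C)[C@@H](CC[Zn]I)C(C)=CC[C@@H]12 | intermediate (not isolated)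
26 | sodium (2Z)-3-iodobut-2-enoate | [Na+].C/C(I)=C/C(=O)[O-] | intermediate (not isolated)
27 | 19-angeloyloxy-labda-7,13Z-dien-15-oic acid | C/C=C(/C)C(=O)OC[C@@]1(C)CCC[C@]2(C)[C@@H](CC/C(C)=C\C(=O)O)C(C)=CC[C@@H]12 | target

Total step count: 15. Longest linear sequence: 13 steps (steps 1–4, 6–13 and 15); steps 5 and 14 are side branches.

Steps most likely to fail

Step 7. The auxiliary may discriminate the two faces of the hindered α-methyl C4 radical poorly, or the slow enolisation of the α-methyl ester may let over-oxidation compete with ring closure. The fallback makes the quaternary C4 after the ring closure instead of in it. It sets out from bromide 8. (1S,2R,5S)-8-Phenylmenthyl 3-oxobutanoate F1 is made from commercial (1S,2R,5S)-8-phenylmenthol and 2,2,6-trimethyl-4H-1,3-dioxin-4-one in refluxing xylene, and its dianion (NaH, n-BuLi, THF, 0 °C) is alkylated with 8 to the α-unsubstituted keto ester F2. Cyclisation with Mn(OAc)3·2H2O, Cu(OAc)2·H2O and Yb(OTf)3 in CF3CH2OH at 0 °C should give the bicyclic β-keto ester F3. The enantiomeric auxiliary is used here because in this lanthanide-chelated manifold the ester sits equatorial in the ring-forming transition state, which inverts the link between the shielded face of C4 and the sense of the ring fusion. C-Methylation (K2CO3, MeI, acetone) is expected on the α face, opposite the C10 methyl, giving the 4α-methyl 4β-ester F4. The conditions of steps 8 to 11 then lead through the Δ7 keto ester F5, the tosylhydrazone F6 and the deoxygenated ester F7 to diol 18, where the route is rejoined.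

Step 9. Hydrazone formation may stall at the ketone flanked by the quaternary C4 with its bulky ester, and the reduction of step 10 may divert to elimination. The fallback removes the oxygen by a radical path. It sets out from 15: NaBH4 in MeOH at 0 °C should attack from the α face and give the 3β-alcohol F8; 1,1'-thiocarbonyldiimidazole and DMAP in refluxing 1,2-dichloroethane give the imidazolylthiocarbonate F9; Barton–McCombie deoxygenation (Bu3SnH, AIBN, toluene, 110 °C) returns to the route at 17.

Step 13. Slow acylation of the neopentyl, axial C19 alcohol at 75 °C may leave time for substitution or elimination at the primary iodide. The fallback keeps C12 as a silyl ether through the acylation. It sets out from diol 18: TBSCl (1.05 equiv) and imidazole in CH2Cl2 at −20 °C silylate only the unhindered C12 hydroxyl to give the mono-silyl ether F10; the same mixed-anhydride angeloylation gives the silyl ether angelate F11; HF·pyridine in THF frees the hydroxy angelate F12; and I2, PPh3 and imidazole return to the route at 22.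

Further compounds
F1 | step 7 | (1S,2R,5S)-8-phenylmenthyl 3-oxobutanoate | CC(=O)CC(=O)O[C@H]1C[C@@H](C)CC[C@@H]1C(C)(C)c2ccccc2
F2 | step 7 | (1S,2R,5S)-8-phenylmenthyl (6E,10E)-6,10-dimethyl-3-oxo-13-(pivaloyloxy)trideca-6,10-dienoate | O=C(CC/C(C)=C/CC/C(C)=C/CCOC(=O)C(C)(C)C)CC(=O)O[C@H]1C[C@@H](C)CC[C@@H]1C(C)(C)c2ccccc2
F3 | step 7 | (1S,2R,5S)-8-phenylmenthyl 3-oxo-12-(pivaloyloxy)-13,14,15,16,18-pentanorlabd-8(17)-en-19-oate (C4 enolisable) | O=C(O[C@H]1C[C@@H](C)CC[C@@H]1C(C)(C)c2ccccc2)C3C(=O)CC[C@]4(C)[C@@H](CCOC(=O)C(C)(C)C)C(=C)CC[C@@H]34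
F4 | step 7 | (1S,2R,5S)-8-phenylmenthyl 3-oxo-12-(pivaloyloxy)-13,14,15,16-tetranorlabd-8(17)-en-19-oate | O=C(O[C@H]1C[C@@H](C)CC[C@@H]1C(C)(C)c2ccccc2)[C@@]3(C)C(=O)CC[C@]4(C)[C@@H](CCOC(=O)C(C)(C)C)C(=C)CC[C@@H]34
F5 | step 7 | (1S,2R,5S)-8-phenylmenthyl 3-oxo-12-(pivaloyloxy)-13,14,15,16-tetranorlabd-7-en-19-oate | O=C(O[C@H]1C[C@@H](C)CC[C@@H]1C(C)(C)c2ccccc2)[C@@]3(C)C(=O)CC[C@]4(C)[C@@H](CCOC(=O)C(C)(C)C)C(C)=CC[C@@H]34
F6 | step 7 | C3 tosylhydrazone of F5 | O=C(O[C@H]1C[C@@H](C)CC[C@@H]1C(C)(C)c2ccccc2)[C@@]3(C)C(=NNS(=O)(=O)c5ccc(C)cc5)CC[C@]4(C)[C@@H](CCOC(=O)C(C)(C)C)C(C)=CC[C@@H]34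
F7 | step 7 | (1S,2R,5S)-8-phenylmenthyl 12-(pivaloyloxy)-13,14,15,16-tetranorlabd-7-en-19-oate | O=C(O[C@H]1C[C@@H](C)CC[C@@H]1C(C)(C)c2ccccc2)[C@@]3(C)CCC[C@]4(C)[C@@H](CCOC(=O)C(C)(C)C)C(C)=CC[C@@H]34
F8 | step 9 | (1R,2S,5R)-8-phenylmenthyl 3β-hydroxy-12-(pivaloyloxy)-13,14,15,16-tetranorlabd-7-en-19-oate | O=C(O[C@@H]1C[C@H](C)CC[C@H]1C(C)(C)c2ccccc2)[C@@]3(C)[C@@H](O)CC[C@]4(C)[C@@H](CCOC(=O)C(C)(C)C)C(C)=CC[C@@H]34
F9 | step 9 | 3β-O-(imidazol-1-ylthiocarbonyl) derivative of F8 | O=C(O[C@@H]1C[C@H](C)CC[C@H]1C(C)(C)c2ccccc2)[C@@]3(C)[C@@H](OC(=S)n5ccnc5)CC[C@]4(C)[C@@H](CCOC(=O)C(C)(C)C)C(C)=CC[C@@H]34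
F10 | step 13 | 12-(tert-butyldimethylsilyloxy)-13,14,15,16-tetranorlabd-7-en-19-ol | OC[C@@]1(C)CCC[C@]2(C)[C@@H](CCO[Si](C)(C)C(C)(C)C)C(C)=CC[C@@H]12
F11 | step 13 | 12-(tert-butyldimethylsilyloxy)-13,14,15,16-tetranorlabd-7-en-19-yl angelate | C/C=C(/C)C(=O)OC[C@@]1(C)CCC[C@]2(C)[C@@H](CCO[Si](C)(C)C(C)(C)C)C(C)=CC[C@@H]12
F12 | step 13 | 12-hydroxy-13,14,15,16-tetranorlabd-7-en-19-yl angelate | C/C=C(/C)C(=O)OC[C@@]1(C)CCC[C@]2(C)[C@@H](CCO)C(C)=CC[C@@H]12
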